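## Retrosynthetic overview

- Labels: ring A = prenylated 2,4-dihydroxybenzoyl ring; ring B = central resorcinol ring of the chalcone (C1' acyl, 2'-OH, C3', 4'-OH, C5', C6'); ring C = chalcone 2,4-dihydroxyphenyl; ring D = cyclohexene (C1 methyl-bearing sp2 carbon, C2 =CH, C3 CH–ring B, C4 CH–C=O, C5 CH–ring E, C6 CH2); ring E = 2,4-dihydroxyphenyl on C5.
- Key disconnection: the C3(ring D)–C3'(ring B) bond, made by a stereoconvergent Friedel–Crafts union of two chalcone-derived halves. The enabling feature is that C3 is allylic to the C1=C2 alkene, so ionisation gives a C1–C2–C3 (1-methylcyclohexenyl) cation, while C3' lies between the two phenolic oxygens of ring B (doubly ortho-activated). A temporary bromine at C5' blocks the only competing site.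
- Ring D is disconnected at C3–C4 and C5–C6 to a Diels–Alder reaction of tri-O-acetyl morachalcone A (rings A and E) with 1-acetoxy-3-methylbutadiene. A chiral borate sets C4 and C5; the uncontrolled C3–OAc epimers are both funnelled by the key step into the all-trans C3 configuration.
- Both halves come from Claisen–Schmidt condensations of 2,4-dihydroxyacetophenones with a protected 2,4-dihydroxybenzaldehyde.
- Ring order: rings A, B, C and E are bought as arenes; ring D is the only ring built (step 7), before the union (step 12); debromination and deacetylation finish the route.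

Key step: step 12

Assumption: the borate from 1,1'-bi-2-naphthol is taken to shield one enone face; the ligand enantiomer that leads to the (4S,5R) ring-D configuration is assigned by a pilot run.

## Route

Step 1
Reactants: 1 2,4-dihydroxyacetophenone; 2 prenyl bromide (1-bromo-3-methylbut-2-ene)
Product: 3 3-prenyl-2,4-dihydroxyacetophenone
Conditions: KOH (10% aq.), 0 °C → rt
Reagents that add atoms: none
Why: C-alkylation of the resorcinol dianion in water (phenoxide C-prenylation), where the carbon flanked by both phenoxide oxygens is the most nucleophilic site and the protic medium disfavours O-alkylation; minor O- and C5-alkylated material should be removable by chromatography.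

Step 2
Reactants: 4 2,4-dihydroxybenzaldehyde
Product: 5 2,4-bis(methoxymethoxy)benzaldehyde
Conditions: NaH, MOMCl, DMF, 0 °C → rt
Reagents that add atoms: chloromethyl methyl ether (MOMCl), COCCl
Why: Williamson-type O-alkylation of both phenoxides (MOM protection) gives base-stable acetals for the aldol step.

Step 3
Reactants: 3 3-prenyl-2,4-dihydroxyacetophenone; 5 2,4-bis(methoxymethoxy)benzaldehyde
Product: 6 morachalcone A 2,4-bis(methoxymethyl) ether ((E)-enone)
Conditions: KOH (50% aq.), EtOH, 0 °C → rt
Reagents that add atoms: none
Why: Claisen–Schmidt (crossed aldol) condensation of the methyl ketone enolate with the non-enolisable aldehyde, the (E)-alkene forming by E1cB dehydration under thermodynamic control.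

Step 4
Reactants: 6 morachalcone A 2,4-bis(methoxymethyl) ether
Product: 7 morachalcone A ((E)-1-(2,4-dihydroxy-3-prenylphenyl)-3-(2,4-dihydroxyphenyl)prop-2-en-1-one)
Conditions: HCl (3 M aq.), MeOH, rt, dark
Reagents that add atoms: none
Why: acid-catalysed acetal exchange of the two aryl MOM ethers with methanol under conditions mild enough to leave the prenyl group and the enone intact.

Step 5
Reactants: 7 morachalcone A
Product: 8 morachalcone A 4',2,4-triacetate (2'-OH free)
Conditions: Ac2O (3.3 equiv), pyridine, CH2Cl2, 0 °C
Reagents that add atoms: acetic anhydride, CC(=O)OC(C)=O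
Why: selective O-acetylation, since the 2'-hydroxyl is hydrogen-bonded to the ketone and flanked by the prenyl group, so only the three free phenols should be esterified and the chelating OH needed in step 7 is kept.

Step 6
Reactants: 9 3-methylbut-2-enal
Product: 10 (E)-3-methylbuta-1,3-dien-1-yl acetate
Conditions: isopropenyl acetate, TsOH·H2O (cat.), 90 °C (acetone distilled off); fractional distillation
Reagents that add atoms: isopropenyl acetate, CC(=C)OC(C)=O
Why: acid-catalysed enol-ester exchange (dienol acetate formation) via gamma-deprotonation of the enal, the conjugated dienol being trapped as its thermodynamically preferred (E)-acetate.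

Step 7
Reactants: 8 morachalcone A 4',2,4-triacetate; 10 (E)-3-methylbuta-1,3-dien-1-yl acetate
Product: 11 (4S,5R)-ring-D adduct (C3 epimer mixture): [3-acetoxy-5-(2,4-diacetoxyphenyl)-1-methylcyclohex-1-en-4-yl] (4-acetoxy-2-hydroxy-3-prenylphenyl) ketone
Conditions: B(OPh)3 (20 mol %), 1,1'-bi-2-naphthol (20 mol %, enantiomer giving 11), 4 Å MS, CH2Cl2, rt; 10 (3 equiv)
Reagents that add atoms: none
Why: Diels–Alder reaction of a 2'-hydroxychalcone activated as its chelated chiral borate, in which the (E)-enone fixes the 4,5-trans relationship, the binaphthol ligand shields one enone face and so sets the absolute configuration at C4 and C5, the matched 1-acetoxy/3-methyl pattern of the diene places the acetoxy carbon next to the carbon alpha to the ketone, and the endo/exo outcome at C3 is deliberately left uncontrolled because step 12 erases it.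

Step 8
Reactants: 11 (4S,5R)-ring-D adduct (C3 epimer mixture)
Product: 12 (4S,5R)-ring-D allylic acetate pentaacetate (C3 epimer mixture; ring-A ortho-OH acetylated)
Conditions: Ac2O, pyridine, 4-(dimethylamino)pyridine (cat.), CH2Cl2, 0 °C → rt
Reagents that add atoms: acetic anhydride, CC(=O)OC(C)=O
Why: nucleophile-catalysed acylation of the hindered hydrogen-bonded phenol with a base too weak to trigger E1cB loss of the beta-acetoxy group; capping this phenol removes the internal oxygen nucleophile and the ketone chelate before the cation is generated.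

Step 9
Reactants: 1 2,4-dihydroxyacetophenone
Product: 13 5-bromo-2,4-dihydroxyacetophenone
Conditions: NBS (1.0 equiv), MeCN, 0 °C
Reagents that add atoms: N-bromosuccinimide, O=C1CCC(=O)N1Br
Why: electrophilic aromatic bromination at C5, the site para to the chelated 2-OH and ortho to the 4-OH that halogen electrophiles prefer in this ketone, which installs the temporary blocking group for step 12.

Step 10
Reactants: 4 2,4-dihydroxybenzaldehyde
Product: 14 2,4-diacetoxybenzaldehyde
Conditions: Ac2O, pyridine, CH2Cl2, 0 °C → rt
Reagents that add atoms: acetic anhydride, CC(=O)OC(C)=O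
Why: standard pyridine-mediated acetylation of both phenols gives the aldehyde that carries the electron-withdrawing ring-C protecting groups.

Step 11
Reactants: 13 5-bromo-2,4-dihydroxyacetophenone; 14 2,4-diacetoxybenzaldehyde
Product: 15 (E)-1-(5-bromo-2,4-dihydroxyphenyl)-3-(2,4-diacetoxyphenyl)prop-2-en-1-one
Conditions: BF3·OEt2 (2 equiv), 1,4-dioxane, rt; aq. NaHCO3
Reagents that add atoms: none
Why: Lewis-acid-mediated Claisen–Schmidt condensation in which BF3 chelates the 2-hydroxyaryl ketone, promotes enolisation and aldehyde activation and dehydrates the aldol to the (E)-enone, without the base that would cleave the aryl acetates.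

Step 12
Reactants: 12 (4S,5R)-ring-D allylic acetate pentaacetate (C3 epimer mixture); 15 (E)-1-(5-bromo-2,4-dihydroxyphenyl)-3-(2,4-diacetoxyphenyl)prop-2-en-1-one
Product: 17 (3S,4S,5R)-5'-bromokuwanon I hexaacetate (ring-B hydroxyls free), via allyl cation 16 (not isolated)
Conditions: 15 (2.5 equiv), BF3·OEt2 (0.5 equiv), CH2Cl2/(CF3)2CHOH 4:1, −20 → 0 °C; aq. NaHCO3 (excess 15 recovered)
Reagents that add atoms: none
Why: BF3 ionises both C3 epimers of allylic acetate 12 to the same 1-methylcyclohexenyl cation 16 (C1–C2–C3 of ring D), which is captured at its secondary terminus C3 by C3' of 15, the ring-B carbon flanked by the two phenolic hydroxyls, followed by rearomatisation (Friedel–Crafts allylic alkylation of SN1 type). The closest known reaction type is the Lewis-acid-mediated C2-allylation of resorcinols and resorcylate esters by 3-methylcyclohex-2-enyl cations generated from cyclic allylic alcohols or esters, which gives trans-2-(6-substituted 3-methylcyclohex-2-enyl)resorcinols of the cannabinoid type. No ring is closed; the step is an intermolecular union of the two halves. The new stereocentre C3 is controlled by the adjacent C4 stereocentre: the arene should approach the planar cation anti to the vicinal aroyl group, giving the 3,4-trans and therefore all-trans (3,5-cis) arrangement, which is also the all-equatorial and most stable one, so the epimer mixture from step 7 converges on one configuration. The step needs site selectivity on the arene (secured by the bromine at C5', which blocks the only other activated position, and by the acetates that make rings A, C and E too electron-poor to compete), regioselectivity on the cation (attack at secondary C3 rather than tertiary C1 is sterically favoured and leaves the trisubstituted alkene) and capture faster than loss of the C4 proton (secured by excess 15, low temperature and the non-chelated ring-A ketone). C4 and C5 are not touched, so the enantiomeric purity set in step 7 should be carried into 17.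

Step 13
Reactants: 17 (3S,4S,5R)-5'-bromokuwanon I hexaacetate
Product: 18 (3S,4S,5R)-kuwanon I hexaacetate (ring-B hydroxyls free)
Conditions: Pd(OAc)2 (5 mol %), PPh3 (20 mol %), HCO2Na, DMF, 70 °C
Reagents that add atoms: none
Why: palladium-catalysed transfer hydrodehalogenation, in which zerovalent palladium inserts into the aryl C–Br bond, formate replaces bromide and loses CO2, and Ar–H is reductively eliminated; with a homogeneous phosphine catalyst no free palladium hydride should build up to reduce the enone or the trisubstituted alkenes, and any acetate migration is harmless because step 14 removes all acetates.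

Step 14
Reactants: 18 (3S,4S,5R)-kuwanon I hexaacetate
Product: 19 kuwanon I
Conditions: K2CO3, MeOH, 0 °C → rt, Ar; then dilute aq. HCl to pH 5
Reagents that add atoms: none
Why: base-catalysed methanolysis of the six aryl acetates; the only epimerisable centre, C4, already has the thermodynamically preferred trans,trans arrangement, and short exposure at low temperature should avoid chalcone-to-flavanone cyclisation.

## Compound list

1 | 2,4-dihydroxyacetophenone | CC(=O)c1ccc(O)cc1O | starting material
2 | prenyl bromide (1-bromo-3-methylbut-2-ene) | CC(C)=CCBr | starting material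
3 | 3-prenyl-2,4-dihydroxyacetophenone | CC(=O)c1ccc(O)c(CC=C(C)C)c1O | intermediate
4 | 2,4-dihydroxybenzaldehyde | O=Cc1ccc(O)cc1O | starting material
5 | 2,4-bis(methoxymethoxy)benzaldehyde | COCOc1ccc(C=O)c(OCOC)c1 | intermediate
6 | morachalcone A 2,4-bis(methoxymethyl) ether, (E) | CC(C)=CCc1c(O)ccc(C(=O)/C=C/c2ccc(OCOC)cc2OCOC)c1O | intermediate
7 | morachalcone A, (E) | CC(C)=CCc1c(O)ccc(C(=O)/C=C/c2ccc(O)cc2O)c1O | intermediate
8 | morachalcone A 4',2,4-triacetate (2'-OH free), (E) | CC(C)=CCc1c(OC(C)=O)ccc(C(=O)/C=C/c2ccc(OC(C)=O)cc2OC(C)=O)c1O | intermediate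
9 | 3-methylbut-2-enal | CC(C)=CC=O | starting material
10 | (E)-3-methylbuta-1,3-dien-1-yl acetate | CC(=C)/C=C/OC(C)=O | intermediate
11 | (4S,5R)-ring-D Diels–Alder adduct, 4,5-trans, C3-OAc epimer mixture, ring-A ortho-OH free | CC(C)=CCc1c(OC(C)=O)ccc(C(=O)[C@@H]2C(OC(C)=O)C=C(C)C[C@H]2c2ccc(OC(C)=O)cc2OC(C)=O)c1O | intermediate
12 | (4S,5R)-ring-D allylic acetate pentaacetate, 4,5-trans, C3 epimer mixture | CC(C)=CCc1c(OC(C)=O)ccc(C(=O)[C@@H]2C(OC(C)=O)C=C(C)C[C@H]2c2ccc(OC(C)=O)cc2OC(C)=O)c1OC(C)=O | intermediate
13 | 5-bromo-2,4-dihydroxyacetophenone | CC(=O)c1cc(Br)c(O)cc1O | intermediate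
14 | 2,4-diacetoxybenzaldehyde | CC(=O)Oc1ccc(C=O)c(OC(C)=O)c1 | intermediate
15 | (E)-1-(5-bromo-2,4-dihydroxyphenyl)-3-(2,4-diacetoxyphenyl)prop-2-en-1-one | CC(=O)Oc1ccc(/C=C/C(=O)c2cc(Br)c(O)cc2O)c(OC(C)=O)c1 | intermediate
16 | ring-D allyl cation (C1–C2–C3), C4 and C5 as in 12 | CC(C)=CCc1c(OC(C)=O)ccc(C(=O)[C@@H]2[CH+]C=C(C)C[C@H]2c2ccc(OC(C)=O)cc2OC(C)=O)c1OC(C)=O | intermediate (not isolated)
17 | (3S,4S,5R)-5'-bromokuwanon I hexaacetate, all-trans, ring-B hydroxyls free | CC(C)=CCc1c(OC(C)=O)ccc(C(=O)[C@@H]2[C@@H](c3c(O)c(Br)cc(C(=O)/C=C/c4ccc(OC(C)=O)cc4OC(C)=O)c3O)C=C(C)C[C@H]2c2ccc(OC(C)=O)cc2OC(C)=O)c1OC(C)=O | intermediate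
18 | (3S,4S,5R)-kuwanon I hexaacetate, all-trans, ring-B hydroxyls free | CC(C)=CCc1c(OC(C)=O)ccc(C(=O)[C@@H]2[C@@H](c3c(O)ccc(C(=O)/C=C/c4ccc(OC(C)=O)cc4OC(C)=O)c3O)C=C(C)C[C@H]2c2ccc(OC(C)=O)cc2OC(C)=O)c1OC(C)=O | intermediate
19 | kuwanon I, (3S,4S,5R) in ring-D numbering, all-trans | CC(C)=CCc1c(O)ccc(C(=O)[C@@H]2[C@@H](c3c(O)ccc(C(=O)/C=C/c4ccc(O)cc4O)c3O)C=C(C)C[C@H]2c2ccc(O)cc2O)c1O | target

## Step count and risks

Total steps: 14. Longest linear sequence: 9 steps (steps 1, 3, 4, 5, 7, 8, 12, 13, 14).

Steps most likely to fail:

1. Step 12. E1 loss of the C4 proton from the allyl cation (an irreversible leak to the ring-D dienone, which also destroys the C4 stereocentre) may outrun capture by the deactivated and valuable arene. The fallback sets out from 12 and 13: the cheap ketone 13 is used as the arene in large excess under the same ionising conditions, so that the union is made at the acetophenone stage and gives the ring-B bromo methyl ketone F1. The enone is then built afterwards by the BF3·OEt2-mediated Claisen–Schmidt condensation of F1 with 14, which returns to the route at 17.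

2. Step 7. Decomposition or oligomerisation of the dienyl acetate by the boron Lewis acid, or insufficient facial discrimination by the catalyst, would erode yield or enantiomeric purity. The fallback sets out from 9 and replaces catalyst control by auxiliary control with diastereomer separation. Dienolate O-acylation of 9 (KOtBu, THF, −78 °C, then (S)-2-methoxy-2-phenylacetyl chloride) gives the chiral dienyl ester F2. Its Diels–Alder reaction with 8 under achiral B(OPh)3 gives the ring-D adducts F3, in which the two ring-D enantiomeric series are diastereomers; the (4S,5R) series is isolated by chromatography. Acetylation of the ring-A ortho-OH as in step 8 gives F4, which is used in step 12 in place of 12 (the O-methylmandelate leaves on ionisation), returning to the route at 17.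

3. Step 13. Conjugate reduction of the chalcone enone, or sluggish oxidative addition at the electron-rich ortho-hydroxylated bromide, would spoil the chemoselective debromination. The fallback sets out from 17 and removes the bromine at a different stage by a hydride-free mechanism. Methanolysis of the six acetates first (K2CO3, MeOH, as in step 14) gives 5'-bromokuwanon I F5. The bromine, ortho to one ring-B hydroxyl and para to the other, is then removed by halophilic reductive debromination of the phenol keto tautomer (Na2SO3, Et3N, ascorbic acid, MeOH/H2O, 60 °C), where the phenoxide-rich chalcone should resist sulfite addition; this returns to the route at the target 19.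

Further compounds
F1 | step 12 | (3S,4S,5R)-ring-B bromo methyl ketone tetraacetate (union product of 12 with 13) | CC(C)=CCc1c(OC(C)=O)ccc(C(=O)[C@@H]2[C@@H](c3c(O)c(Br)cc(C(C)=O)c3O)C=C(C)C[C@H]2c2ccc(OC(C)=O)cc2OC(C)=O)c1OC(C)=O
F2 | step 7 | (E)-3-methylbuta-1,3-dien-1-yl (S)-2-methoxy-2-phenylacetate | CO[C@H](C(=O)O/C=C/C(C)=C)c1ccccc1
F3 | step 7 | (4S,5R)-ring-D adduct with C3 (S)-O-methylmandelate, C3 epimer mixture, ring-A ortho-OH free | CC(C)=CCc1c(OC(C)=O)ccc(C(=O)[C@@H]2C(OC(=O)[C@@H](OC)c3ccccc3)C=C(C)C[C@H]2c2ccc(OC(C)=O)cc2OC(C)=O)c1O
F4 | step 7 | (4S,5R)-ring-D adduct with C3 (S)-O-methylmandelate, ring-A ortho-OH acetylated | CC(C)=CCc1c(OC(C)=O)ccc(C(=O)[C@@H]2C(OC(=O)[C@@H](OC)c3ccccc3)C=C(C)C[C@H]2c2ccc(OC(C)=O)cc2OC(C)=O)c1OC(C)=O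
F5 | step 13 | (3S,4S,5R)-5'-bromokuwanon I | CC(C)=CCc1c(O)ccc(C(=O)[C@@H]2[C@@H](c3c(O)c(Br)cc(C(=O)/C=C/c4ccc(O)cc4O)c3O)C=C(C)C[C@H]2c2ccc(O)cc2O)c1O
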